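If you want the length of a chain from a flask that shows how much monomer went into chains, you need a second number, the count of chains, and the runs do not give it.

| setting | midnight | dusk | west | north-east |
|---|---|---|---|---|
| free monomer | 0.10 M | 0.10 M | 0.10 M | 0.10 M |
| transfer agent | 3 mM | 3 mM | 3.00 mM | 3.00 mM |
| initiator | 1.1 mM | 4.1 mM | 2.0 mM | 6.0 mM |
| remark | run made earlier | run made earlier |  |  |
| time |  |  | 20 h | 20 h |

| run | time / h | monomer in chains / % |
|---|---|---|
| midnight | 1.00 | 3 |
| midnight | 1.50 | 5 |
| midnight | 2.50 | 5 |
| midnight | 4.00 | 11 |
| midnight | 6.00 | 13 |
| midnight | 10.0 | 17 |
| midnight | 15.0 | 21 |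
| dusk | 0.833 | 9 |
| dusk | 2.00 | 18 |
| dusk | 4.00 | 28 |
| dusk | 6.00 | 35 |
| dusk | 8.00 | 42 |
| dusk | 12.0 | 52 |
| dusk | 15.0 | 54 |

(each reading ± 2 percentage points)

- which of the two ends with the longer chains by the average number of monomer units in a chain (chains begun, living or dead) ("neither" if they lie within 10%) (west / north-east / neither)
- average number of monomer units in a chain (chains begun, living or dead) at the end, west
- average number of monomer units in a chain (chains begun, living or dead) at the end, north-east

- the average divides the monomer in chains by the number of chains begun, living and dead together
- the earlier runs were read with a standard deviation of 2 percentage points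
- the earlier runs do not show the number of chains; that part of a forecast is a guess

So freeze that count. My own guess is that each initiator charged begins one chain by the end, and that the transfer agent ends a chain without adding to the count. The average length L (the number-average degree of polymerisation) is then monomer in chains divided by initiator charged. The last readings, at 15.0 h, give L = 19.1 for midnight and 13.2 for dusk, each with the scatter of its reading. Dusk is shorter, so L is no constant of these runs.

Their ratio gives, as a reading with that same scatter, s = 0.282, the length exponent, which is the fall in ln L per unit rise in the ln of the initiator charge. Scaling midnight to west gives 16.1. Scaling dusk to north-east, a step beyond the charges tried, gives 11.8. I leave the gap from 15.0 h to 20 h unfilled. West comes out longer by a factor of 1.36, outside the margin of 10%, so my answer is west.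

The forecast differs: it says neither, with 8.7 (6.5 to 11.5) for west and 9.4 (7 to 13) for north-east. It counts chains as “3 mM from transfer agent plus initiator-derived chains”, roughly 4.4 mM in west.

The simulation gives 16.8 for west and 11.9 for north-east, so west ends longer.

    free monomer + initiator → living end + monomer in chains (k = 0.00333 L mol⁻¹ s⁻¹)
    free monomer + living end → monomer in chains + living end, rate k2*[living end]*[free monomer] (k = 0.00820 L mol⁻¹ s⁻¹)
    living end + transfer agent → dead chain (kL = 0.0101 L mol⁻¹ s⁻¹)
    free monomer → uncatalysed product (k = 1.16 × 10⁻⁵ s⁻¹)

The two part on the count: in west, living ends and dead chains at 20.0 h sum to 2.00 mM, the initiator charge of 2.0 mM. In north-east they sum to 5.99 mM, against a charge of 6.0 mM. My s had given 16.1 and 11.8. Now take one more flask, like north-east but charged with 1.50 mM of initiator. Scaling midnight with the same s gives 17.5. In that flask monomer in chains stands at 26.1%, and its average length at 20.0 h is 17.4.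

The runs were generated by integration for substances that don't exist, noise included.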